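## Structural features

The target is an achiral 2,3,4,6,7-pentasubstituted benzofuran: furan ring A is fused to benzene ring B across C3a–C7a, and a separate benzene ring C is joined to ring B by the biaryl bond C6–C1'. Ring A carries a methoxycarbonylmethyl chain on C2 and a methyl group on C3. Ring B carries para-related methoxy groups on C4 and C7 and has C5 as its only CH, and ring C has one hydroxyl group on C4', para to the biaryl bond. There are no stereocentres, so the problem is purely one of regiochemistry. The fragile sites are the C2 methylene (activated by furan and ester, so prone to enolisation, condensation and saponification), the methyl ester towards organometallic reagents and hydroxide, the free phenol, and the electron-rich 4,7-dimethoxybenzofuran, which is easily oxidised to the 4,7-quinone. The real difficulty is C6, where the aryl group sits beside the C7 methoxy group on a crowded ring, together with the contiguous C3a–C4–C5–C6–C7–C7a pattern. The key step uses the fact that ring C has a single heteroatom para to C1'. C1' and C6' can then come from a two-carbon alkene carrying a sulfonyl leaving group on the carbon bound to C6, and C2'–C5' from a four-carbon diene whose oxygenated carbon becomes C4'.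

## Logic of the disconnections

18 is opened across C1'–C2' and C5'–C6', after formal re-addition of methanol and benzenesulfinic acid, which leads to 14 and 15. The cut removes ring C completely and leaves only a two-carbon handle on C6, and the hydroxyl group arrives unprotected. The forward step must be regioselective at a hindered 1,1-disubstituted alkene, and both eliminations must spare the methyl ester.

14 is cut at the C–S bond of its internal vinyl carbon, giving 12 and 13. A branched addition of the S–H bond across the triple bond of 12 builds this carbon in one step from a cheap salt. The forward step must be Markovnikov-selective and must not touch the benzofuran.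

12 is traced through 11 to 9 and 10 by cutting the C6–C(sp) bond. The bromine of 9 is the handle that the first step of the route installs, and 10 supplies both carbons. The forward coupling has to work at an electron-rich C–Br bond flanked by a methoxy group, with an amine base that leaves the ester alone, and desilylation is then done in methanol so that ester exchange is degenerate.

9 is cut at C3–C3a, with the C2=C3 double bond returned to a ketone, giving 8. All of ring A and both of its substituents then come from one acyclic keto ester. The ring carbon that must attack is the only free position ortho to the ether oxygen and is further activated by the neighbouring methoxy group. The forward step needs an acid strong enough for cyclodehydration but mild to ester and aryl ethers.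

8 is cut at the O1–C2 ether bond into 5 and 7, and 7 is one bromination away from 6. This reduces the problem to a trisubstituted phenol and a five-carbon electrophile. The forward substitution at the bromo ketone must outrun base-induced loss of HBr from 7.

5 is traced to 3 by exchanging its hydroxyl group for a formyl group, then to 2 by removing the O-methyl group, then to 1 by removing bromine. In 1 the hydroxyl group directs bromination to its only free ortho position, which gives the 1,2,3-pattern around the central oxygen. The two positions flanking that oxygen are equivalent in pattern, so the formyl carbon can serve as the latent oxygen O1 and the bromine as the later carbon handle. The opposite assignment would need an acetal, an organolithium hydroxylation and a ring closure para to a deactivating formyl group, and this assignment avoids all three. The forward step needs aryl migration, not hydride migration, in the peracid oxidation of 3.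

## Other disconnections considered

Alternative 1: Ring B would be made last by a Moore rearrangement. The cut is C3a–C4 and leads to the furyl hydroxycyclobutenone A2. A2 would come from the 5-lithio derivative of the silyl-protected furan A4 and the arylcyclobutenedione A3, with addition at the carbonyl next to the aryl-bearing carbon. On heating in toluene, A2 should open in a four-electron conrotatory process, with the hydroxyl group turning outward, to a dienylketene. Six-electron electrocyclisation of the ketene carbon onto the free furan β-carbon and tautomerisation would give hydroquinone A1.
- In its favour: the connectivity of A2 fixes all six carbons of ring B, both oxygens and the C6 aryl group, the step needs no reagent, and the biaryl bond is inherited from A3 and never made at a crowded arene.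
- Against it here: the organolithium step excludes the ester, so the chain travels as a silyl ether and must later be deprotected, oxidised by two levels and esterified. A1 is an air-sensitive hydroquinone that needs double O-methylation, the benzyl ether must be removed at the end, and A3 may suffer conjugate addition or deprotonation at its vinylic CH.
- Comparison: on structure it is the better plan for the substitution pattern of ring B, which the chosen route takes over from classical aromatic substitution. On mechanism the two are equal, both being pericyclic ring constructions that end in tautomerisation to an arene with no stereocontrol needed. On step economy it is clearly worse, with about five operations after A1 against none after the chosen key step, and longer access to A3 and A4.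

Alternative 2: Ring A would be closed last at C2=C3 by a Perkin-type cyclisation. The cut leads to the 2-(2-acetylaryloxy)succinic acid A6. Heating A6 with acetic anhydride and NaOAc should form a mixed-anhydride enolate at the aryloxy-bearing carbon. This would add to the ortho acetyl carbonyl in a five-membered aldol closure, and decarboxylative dehydration would give the benzofuranylacetic acid A5.
- In its favour: the reaction type is classical, the C3–C3a bond already exists in the acetophenone so no ring closure onto an arene is needed, the acetic acid chain emerges directly, and the biaryl bond could be made early by a routine cross-coupling.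
- Against it here: the acetyl group is flanked by two ortho substituents and is twisted and poorly electrophilic. The succinic acid can close to a cyclic anhydride, and the aryloxide lies β to the second carboxyl group, so hot basic anhydride conditions invite its elimination. A6 needs a pentasubstituted acetophenone made by regioselective acylation, and esterification and debenzylation follow A5.
- Comparison: it is the better plan for forming the C6–C1' bond with certainty. It is equal in the absence of stereochemical demands. It is worse in needing a phenol protecting group and two steps after its key step, and in a ring closure that competes with β-elimination, whereas the acid cyclodehydration of the chosen route has no such base-induced pathway.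

Alternative 3: Ring B would be closed at C5=C6 by an aldol condensation that gives the quinone. The cut leads to the tetrasubstituted furan A8, which has an acetyl group on one β-carbon and an aryl 1,2-dione on the neighbouring α-carbon. With a mild amine base, the enolate of the acetyl methyl group should add to the aryl ketone in a six-membered closure, and loss of water would give the 6-arylbenzofuran-4,7-dione A7.
- In its favour: the conditions are mild, the 1,2-dione is a strong electrophile, six-membered closure onto the aryl ketone is preferred over five-membered closure onto the furyl ketone, and the 4,7-dioxygenation and the C6 aryl group follow from the carbonyl pattern alone.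
- Against it here: A7 must be reduced and O-methylated twice in the presence of the acidic C2 methylene, with a risk of C-methylation, and then debenzylated. The amine can add to the quinone, the ester methylene of A8 is a second enolisable site that can attack the dione of another molecule, and A8 with four different carbon substituents is itself a long synthesis.
- Comparison: it is the better plan in the mildness of its key step and in setting the ring B oxygens independently of aromatic substitution rules. It is equal in having no stereochemical issue. It is worse in step economy, with three operations after A7 and a difficult precursor, and in chemoselectivity around the C2 methylene.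

Key step: step 10

Remark on the chemistry: 7, 8, 16 and 17 are racemic (16 also a mixture of diastereomers). All these stereocentres are erased before the achiral target, so no stereocontrol is planned.

## Route

Step 1
Reactants: 1 2-hydroxy-5-methoxybenzaldehyde
Product: 2 3-bromo-2-hydroxy-5-methoxybenzaldehyde
Conditions: Br2 (1.05 equiv), NaOAc, AcOH, rt
Reagents that add atoms: bromine, BrBr
Why: Electrophilic aromatic bromination; the hydroxyl group directs to its only free ortho position, which is also meta to the formyl group, so a single regioisomer is expected.

Step 2
Reactants: 2 3-bromo-2-hydroxy-5-methoxybenzaldehyde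
Product: 3 3-bromo-2,5-dimethoxybenzaldehyde
Conditions: MeI, K2CO3, DMF, rt
Reagents that add atoms: iodomethane, CI
Why: Williamson O-methylation of an acidic salicylaldehyde hydroxyl group; carbonate is sufficient and the formyl group and aryl bromide are untouched.

Step 3
Reactants: 3 3-bromo-2,5-dimethoxybenzaldehyde
Product: 5 3-bromo-2,5-dimethoxyphenol, via 3-bromo-2,5-dimethoxyphenyl formate 4 (not isolated)
Conditions: mCPBA, CH2Cl2, 0 °C → rt; then solvent exchanged for MeOH, HCl (cat.), rt
Reagents that add atoms: 3-chloroperoxybenzoic acid, OOC(=O)c1cccc(Cl)c1
Why: Baeyer–Villiger (Dakin-type) oxidation; the electron-rich ortho-methoxy aryl group should migrate in preference to hydride, and the labile aryl formate is cleaved by acid-catalysed transesterification with methanol.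

Step 4
Reactants: 6 methyl levulinate
Product: 7 methyl 3-bromo-4-oxopentanoate (racemic)
Conditions: Br2 (1.0 equiv), CH2Cl2, 0 °C → rt; fractional distillation
Reagents that add atoms: bromine, BrBr
Why: Acid-catalysed α-bromination of a ketone through the more substituted enol, which in a non-hydroxylic solvent favours C3 over C5; the minor 5-bromo isomer is removed by distillation.

Step 5
Reactants: 5 3-bromo-2,5-dimethoxyphenol; 7 methyl 3-bromo-4-oxopentanoate
Product: 8 methyl 3-(3-bromo-2,5-dimethoxyphenoxy)-4-oxopentanoate (racemic)
Conditions: K2CO3 (1.2 equiv), acetone, 0 °C → rt, slow addition of 7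
Reagents that add atoms: methyl 3-bromo-4-oxopentanoate (7), COC(=O)CC(Br)C(C)=O
Why: Williamson ether synthesis by SN2 displacement at a carbonyl-activated α-bromo ketone; a weak base and low temperature are chosen so that substitution outruns dehydrobromination of 7 and retro-oxa-Michael cleavage of 8.

Step 6
Reactants: 8 methyl 3-(3-bromo-2,5-dimethoxyphenoxy)-4-oxopentanoate
Product: 9 methyl 2-(6-bromo-4,7-dimethoxy-3-methylbenzofuran-2-yl)acetate
Conditions: MeSO3H, CH2Cl2, 0 °C → rt
Reagents that add atoms: none
Why: Acid-mediated cyclodehydration of an α-aryloxy ketone (intramolecular Friedel–Crafts hydroxyalkylation, then dehydration to the furan); the only free ortho position is activated by the ether oxygen and the adjacent methoxy group, and the stereocentre of 8 is erased.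

Step 7
Reactants: 9 methyl 2-(6-bromo-4,7-dimethoxy-3-methylbenzofuran-2-yl)acetate; 10 ethynyltrimethylsilane
Product: 11 methyl 2-{4,7-dimethoxy-3-methyl-6-[(trimethylsilyl)ethynyl]benzofuran-2-yl}acetate
Conditions: Pd(PPh3)2Cl2 (5 mol %), CuI (5 mol %), Et3N, DMF, 80 °C (sealed vessel)
Reagents that add atoms: ethynyltrimethylsilane (10), C#C[Si](C)(C)C
Why: Sonogashira coupling; oxidative addition of zerovalent palladium into the aryl C–Br bond, transmetallation from the copper acetylide and reductive elimination, with an amine base that leaves the ester and its methylene alone.

Step 8
Reactants: 11 methyl 2-{4,7-dimethoxy-3-methyl-6-[(trimethylsilyl)ethynyl]benzofuran-2-yl}acetate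
Product: 12 methyl 2-(6-ethynyl-4,7-dimethoxy-3-methylbenzofuran-2-yl)acetate
Conditions: K2CO3 (cat.), MeOH, rt
Reagents that add atoms: none
Why: Methoxide-catalysed protodesilylation of an alkynylsilane; in methanol any ester exchange regenerates the same methyl ester.

Step 9
Reactants: 12 methyl 2-(6-ethynyl-4,7-dimethoxy-3-methylbenzofuran-2-yl)acetate; 13 sodium benzenesulfinate
Product: 14 methyl 2-{4,7-dimethoxy-3-methyl-6-[1-(phenylsulfonyl)vinyl]benzofuran-2-yl}acetate
Conditions: PhSO2H (liberated from 13 with 1 M HCl, extracted into CH2Cl2 and used at once), Pd(PPh3)4 (5 mol %), THF, 50 °C
Reagents that add atoms: sodium benzenesulfinate (13), [Na+].[O-]S(=O)c1ccccc1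
Why: Metal-catalysed Markovnikov hydrosulfonylation of a terminal aryl alkyne with a sulfinic acid; the acid adds oxidatively to zerovalent palladium, hydropalladation places the metal on the internal aryl-bearing carbon, and C–S reductive elimination gives the branched vinyl sulfone, a regiochemistry reinforced by the electron-rich aryl group.

Step 10
Reactants: 14 methyl 2-{4,7-dimethoxy-3-methyl-6-[1-(phenylsulfonyl)vinyl]benzofuran-2-yl}acetate; 15 trans-1-methoxy-3-(trimethylsilyloxy)buta-1,3-diene
Product: 18 phenylcandilide B, via silyl enol ether cycloadduct 16 (not isolated), via sulfonyl cyclohexenone 17 (not isolated)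
Conditions: 15 (4 equiv), toluene, 120 °C (sealed tube); then 1 M HCl, THF, 0 °C → rt; then DBU (3 equiv), THF, rt → 50 °C
Reagents that add atoms: trans-1-methoxy-3-(trimethylsilyloxy)buta-1,3-diene (15), CO/C=C/C(=C)O[Si](C)(C)C
Why: A thermal normal-demand [4+2] cycloaddition joins the unsubstituted, most nucleophilic terminus of 15 to the CH2 carbon of the sulfone-polarised alkene and the methoxy-bearing terminus to the carbon carrying sulfonyl and benzofuranyl, forming C5'–C6' and C1'–C2' and closing ring C in one concerted, asynchronous cycloaddition to give 16. The closest known reaction type is the Diels–Alder reaction of 1-methoxy-3-silyloxydienes with vinyl sulfones used as alkyne equivalents, followed by aromatising elimination. Dilute acid hydrolyses the silyl enol ether, and the resulting β-methoxy ketone loses methanol by E1cB to give enone 17. In 17 the C1'–S bond is tertiary, allylic and benzylic to an electron-rich arene, so DBU should remove benzenesulfinate together with a C6' hydrogen in an E2 process with E1 character. The cyclohexa-2,4-dienone so formed is the keto tautomer of the phenol and should enolise at once, aromatisation being the driving force. The two stereocentres of 16 (C1' and C2') form without control and are both erased, so no stereocontrol is needed. The selectivity required is regiochemical, with the oxygenated carbon para to C1', and it is secured by the match between the polarisation of the sulfonyl alkene and that of the diene; the opposite orientation would give the meta phenol. The ester and aryl ethers should tolerate heat, dilute acid and the amidine base, and the phenol emerges without a protecting group.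

## Compound list

1 | 2-hydroxy-5-methoxybenzaldehyde | COc1ccc(O)c(C=O)c1 | starting material
2 | 3-bromo-2-hydroxy-5-methoxybenzaldehyde | COc1cc(Br)c(O)c(C=O)c1 | intermediate
3 | 3-bromo-2,5-dimethoxybenzaldehyde | COc1cc(Br)c(OC)c(C=O)c1 | intermediate
4 | 3-bromo-2,5-dimethoxyphenyl formate (not isolated) | COc1cc(Br)c(OC)c(OC=O)c1 | intermediate
5 | 3-bromo-2,5-dimethoxyphenol | COc1cc(Br)c(OC)c(O)c1 | intermediate
6 | methyl levulinate (methyl 4-oxopentanoate) | COC(=O)CCC(C)=O | starting material
7 | methyl 3-bromo-4-oxopentanoate (racemic) | COC(=O)CC(Br)C(C)=O | intermediate
8 | methyl 3-(3-bromo-2,5-dimethoxyphenoxy)-4-oxopentanoate (racemic) | COC(=O)CC(Oc1cc(OC)cc(Br)c1OC)C(C)=O | intermediate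
9 | methyl 2-(6-bromo-4,7-dimethoxy-3-methylbenzofuran-2-yl)acetate | COC(=O)Cc1oc2c(OC)c(Br)cc(OC)c2c1C | intermediate
10 | ethynyltrimethylsilane | C#C[Si](C)(C)C | starting material
11 | methyl 2-{4,7-dimethoxy-3-methyl-6-[(trimethylsilyl)ethynyl]benzofuran-2-yl}acetate | COC(=O)Cc1oc2c(OC)c(C#C[Si](C)(C)C)cc(OC)c2c1C | intermediate
12 | methyl 2-(6-ethynyl-4,7-dimethoxy-3-methylbenzofuran-2-yl)acetate | COC(=O)Cc1oc2c(OC)c(C#C)cc(OC)c2c1C | intermediate
13 | sodium benzenesulfinate | [Na+].[O-]S(=O)c1ccccc1 | starting material
14 | methyl 2-{4,7-dimethoxy-3-methyl-6-[1-(phenylsulfonyl)vinyl]benzofuran-2-yl}acetate | COC(=O)Cc1oc2c(OC)c(C(=C)S(=O)(=O)c3ccccc3)cc(OC)c2c1C | intermediate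
15 | trans-1-methoxy-3-(trimethylsilyloxy)buta-1,3-diene | CO/C=C/C(=C)O[Si](C)(C)C | starting material
16 | methyl 2-{4,7-dimethoxy-6-[2-methoxy-1-(phenylsulfonyl)-4-(trimethylsilyloxy)cyclohex-3-en-1-yl]-3-methylbenzofuran-2-yl}acetate (racemic mixture of diastereomers, not isolated) | COC1C=C(O[Si](C)(C)C)CCC1(c1cc(OC)c2c(C)c(CC(=O)OC)oc2c1OC)S(=O)(=O)c1ccccc1 | intermediate
17 | methyl 2-{4,7-dimethoxy-3-methyl-6-[4-oxo-1-(phenylsulfonyl)cyclohex-2-en-1-yl]benzofuran-2-yl}acetate (racemic, not isolated) | O=C1C=CC(CC1)(c1cc(OC)c2c(C)c(CC(=O)OC)oc2c1OC)S(=O)(=O)c1ccccc1 | intermediate
18 | phenylcandilide B, methyl 2-[6-(4-hydroxyphenyl)-4,7-dimethoxy-3-methylbenzofuran-2-yl]acetate | COC(=O)Cc1oc2c(OC)c(-c3ccc(O)cc3)cc(OC)c2c1C | target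

## Step count and least certain steps

Total step count: 10. Longest linear sequence: 9 steps (steps 1, 2, 3, 5, 6, 7, 8, 9 and 10 from 1); step 4 is a one-step side branch.

Step 10 (key step). The most likely problem is a slow cycloaddition. The dienophile is 1,1-disubstituted, only moderately activated and twisted against the arene with its ortho methoxy group, so thermal decomposition and oligomerisation of 15 may outrun the desired reaction. Loss of benzenesulfinate from 17 may also be reluctant, because the C6' hydrogen is not acidified, and under DBU the enolisable C2 methylene could add to the enone of another molecule. The fallback gives up the de novo construction of ring C. It sets out from 9: Suzuki–Miyaura coupling with 4-hydroxyphenylboronic acid (Pd(OAc)2, SPhos, K3PO4, dioxane/H2O, 80 °C) should give 18 directly. It makes no new compound (entry F0) and returns to the route at 18.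

Step 5. The most likely problem is base-induced dehydrobromination of 7 to methyl 4-oxopent-2-enoate. The phenoxide would then add in a conjugate sense at the carbon next to the ester group, which gives the wrong constitution, and 8 itself can lose phenoxide by retro-oxa-Michael reaction. The fallback sets out from 5 and uses an electrophile with no hydrogen on a neighbouring saturated carbon:
- alkylation with methyl 2-chloroacetoacetate (K2CO3, acetone, reflux) should give methyl 2-(3-bromo-2,5-dimethoxyphenoxy)-3-oxobutanoate F1;
- cyclodehydration (MeSO3H, CH2Cl2) should give methyl 6-bromo-4,7-dimethoxy-3-methylbenzofuran-2-carboxylate F2;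
- saponification (LiOH, THF/H2O) should give 6-bromo-4,7-dimethoxy-3-methylbenzofuran-2-carboxylic acid F3;
- Arndt–Eistert homologation follows through 6-bromo-4,7-dimethoxy-3-methylbenzofuran-2-carbonyl chloride F4 ((COCl)2, DMF cat.) and 1-(6-bromo-4,7-dimethoxy-3-methylbenzofuran-2-yl)-2-diazoethan-1-one F5 (Me3SiCHN2, MeCN/THF);
- Wolff rearrangement of F5 in methanol (PhCO2Ag cat., Et3N) returns to the route at 9.

Step 9. The most likely problem is erosion of regiocontrol by a competing sulfonyl-radical chain, which adds at the terminal carbon and delivers the linear 2-sulfonylvinyl isomer. Disproportionation of the free sulfinic acid and deactivation of the catalyst are further risks. The fallback sets out from 12 and forms the C–S bond at the sulfide oxidation level. Markovnikov hydrothiolation with PhSH (Pd(OAc)2 cat., THF, 40 °C) should give methyl 2-{4,7-dimethoxy-3-methyl-6-[1-(phenylsulfanyl)vinyl]benzofuran-2-yl}acetate F6. Chemoselective oxidation at sulfur with KHSO5 (used as 2KHSO5·KHSO4·K2SO4, MeOH/THF/H2O, 0 °C → rt) returns to the route at 14.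

Step 7. The most likely problem is slow oxidative addition of zerovalent palladium into the electron-rich C–Br bond beside the methoxy group, so that copper-mediated oxidative dimerisation of 10 and hydrodebromination take over. The fallback sets out from 9 and builds the alkyne one carbon at a time. Reductive carbonylation (Pd(OAc)2, di(1-adamantyl)-n-butylphosphine, TMEDA, CO/H2, toluene, 100 °C) should give methyl 2-(6-formyl-4,7-dimethoxy-3-methylbenzofuran-2-yl)acetate F7. Ohira–Bestmann alkynylation with dimethyl (1-diazo-2-oxopropyl)phosphonate (K2CO3, MeOH, rt) returns to the route at 12, bypassing 11.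

## Further compounds

F0 | step 10 | none | none
F1 | step 5 | methyl 2-(3-bromo-2,5-dimethoxyphenoxy)-3-oxobutanoate (racemic) | COC(=O)C(Oc1cc(OC)cc(Br)c1OC)C(C)=O
F2 | step 5 | methyl 6-bromo-4,7-dimethoxy-3-methylbenzofuran-2-carboxylate | COC(=O)c1oc2c(OC)c(Br)cc(OC)c2c1C
F3 | step 5 | 6-bromo-4,7-dimethoxy-3-methylbenzofuran-2-carboxylic acid | OC(=O)c1oc2c(OC)c(Br)cc(OC)c2c1C
F4 | step 5 | 6-bromo-4,7-dimethoxy-3-methylbenzofuran-2-carbonyl chloride | ClC(=O)c1oc2c(OC)c(Br)cc(OC)c2c1C
F5 | step 5 | 1-(6-bromo-4,7-dimethoxy-3-methylbenzofuran-2-yl)-2-diazoethan-1-one | [N-]=[N+]=CC(=O)c1oc2c(OC)c(Br)cc(OC)c2c1C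
F6 | step 9 | methyl 2-{4,7-dimethoxy-3-methyl-6-[1-(phenylsulfanyl)vinyl]benzofuran-2-yl}acetate | COC(=O)Cc1oc2c(OC)c(C(=C)Sc3ccccc3)cc(OC)c2c1C
F7 | step 7 | methyl 2-(6-formyl-4,7-dimethoxy-3-methylbenzofuran-2-yl)acetate | COC(=O)Cc1oc2c(OC)c(C=O)cc(OC)c2c1C
A1 | alternative 1 | 6-(4-benzyloxyphenyl)-2-[2-(tert-butyldimethylsilyloxy)ethyl]-3-methylbenzofuran-4,7-diol | CC(C)(C)[Si](C)(C)OCCc1oc2c(O)c(-c3ccc(OCc4ccccc4)cc3)cc(O)c2c1C
A2 | alternative 1 | 3-(4-benzyloxyphenyl)-4-{5-[2-(tert-butyldimethylsilyloxy)ethyl]-4-methylfuran-2-yl}-4-hydroxycyclobut-2-en-1-one (racemic) | CC(C)(C)[Si](C)(C)OCCc1oc(cc1C)C1(O)C(=CC1=O)c1ccc(OCc2ccccc2)cc1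
A3 | alternative 1 | 3-(4-benzyloxyphenyl)cyclobut-3-ene-1,2-dione | O=C1C=C(c2ccc(OCc3ccccc3)cc2)C1=O
A4 | alternative 1 | tert-butyldimethyl[2-(3-methylfuran-2-yl)ethoxy]silane | CC(C)(C)[Si](C)(C)OCCc1occc1C
A5 | alternative 2 | 2-[6-(4-benzyloxyphenyl)-4,7-dimethoxy-3-methylbenzofuran-2-yl]acetic acid | OC(=O)Cc1oc2c(OC)c(-c3ccc(OCc4ccccc4)cc3)cc(OC)c2c1C
A6 | alternative 2 | 2-{[2-acetyl-5-(4-benzyloxyphenyl)-3,6-dimethoxyphenyl]oxy}succinic acid (racemic) | OC(=O)CC(Oc1c(OC)c(-c2ccc(OCc3ccccc3)cc2)cc(OC)c1C(C)=O)C(O)=O
A7 | alternative 3 | methyl 2-[6-(4-benzyloxyphenyl)-3-methyl-4,7-dioxo-4,7-dihydrobenzofuran-2-yl]acetate | COC(=O)Cc1oc2c(c1C)C(=O)C=C(c1ccc(OCc3ccccc3)cc1)C2=O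
A8 | alternative 3 | methyl 2-{4-acetyl-5-[2-(4-benzyloxyphenyl)-2-oxoacetyl]-3-methylfuran-2-yl}acetate | COC(=O)Cc1oc(C(=O)C(=O)c2ccc(OCc3ccccc3)cc2)c(C(C)=O)c1C
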